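## The problem

Target 26 is a trans-dihydroflavonol. Ring C, a chroman-4-one, is fused to the phloroglucinol-type ring A and carries the 4-hydroxy-3-methoxyphenyl ring B at C2 and a hydroxyl at C3. The prenyl group sits at C6 between the C5 and C7 hydroxyls, so the two oxygens ortho to C4a are not equivalent. Only the oxygen para to the prenyl group may become O1; closure through the other gives the 8-prenyl isomer, so the ring A oxygens must be told apart before ring C closes. C3 is alpha to the C4 ketone and C2 is a benzylic ether carbon beta to it, so base opens ring C to a 2'-hydroxychalcone and erases both centres, and the para-oxygenated ring B makes C2 prone to ionisation. Inside the closed ring the trans (diequatorial) arrangement is favoured, so C3 can steer C2 but nothing steers C3; C3 must come from a catalyst- or reagent-controlled event and must never be enolised afterwards. The prenyl alkene will not survive ozone, peracids, electrophilic halogen or hydrogenolysis, and under strong acid it adds the neighbouring phenols to give chromans. The feature that opens the route is that C2 and C3 form a 1-aryl-1,2-diol unit between ring B and the C4 carbonyl. If C4 is carried as a vinyl carbon, the C2–C3 bond and both oxygenated stereocentres can be made in one γ-alkoxyallylboration of the ring B aldehyde, and C4 is unveiled as an aldehyde before ring A and its prenyl group arrive.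

## Retrosynthesis

**26 ⇒ 25.** The four O–CH2 bonds of methoxymethyl (MOM) acetals on O5, O7, O3 and O4' are cut. Benzyl ethers would need hydrogenolysis, which the prenyl alkene does not tolerate, and methyl ethers could not be removed beside the 3'-methoxy group. MOM groups also direct the two ring A metalations and survive organolithiums, fluoride and Mitsunobu conditions. The forward step must cleave all four acetals with acid mild enough to leave the prenyl group and the trans ring intact.

**25 ⇒ 24.** The O1–C2 bond is cut, opening ring C to hydroxy ketone 24, in which the phenol para to the prenyl group is the only free phenol. The neighbouring O1–C8a cut would need an electrophilic carbon on an electron-rich ring. Closure by conjugate addition to a chalcone would give up control of C3. Displacement at C2 by the phenol with inversion (Mitsunobu) is stereospecific. It requires 24 to carry C3 as in the target and C2 with the opposite configuration, which is a syn 1,2-diol derivative. The forward reaction must displace faster than the activated β-hydroxy ketone eliminates.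

**24 ⇒ 23 ⇒ 22 ⇒ 21 + 12.** Functional group changes lead back from 24 to the doubly protected ketone 23 and to carbinol 22. Then the C4–C4a bond is cut into aryllithium 21 (from arene 20) and aldehyde 12. Acylation of the arene with an acid derivative would need Lewis acids that the acetals do not survive and would give no regiocontrol. The aryllithium–aldehyde union costs one oxidation but joins two fragments of equal size under conditions that tolerate everything present. The future O1 carries a tetrahydropyranyl (THP) acetal: it cooperates with the neighbouring MOM group in directing the lithiation, contains no silicon that could migrate to the adjacent carbanion or alkoxide, and is cleaved by aqueous acetic acid together with the triethylsilyl ether on the C2 oxygen while the MOM groups stay.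

**12 ⇒ 10 ⇒ 9.** The C4 aldehyde is traced back to the vinyl group of silyl ether 10 and of alcohol 9. Carrying C4 as a vinyl carbon means that the oxidative cleavage is done while the molecule contains no prenyl group. The forward steps must silylate a hindered benzylic alcohol without touching the acetals and must cleave a monosubstituted alkene beside an electron-rich arene.

**9 ⇒ 2 + 7 (key disconnection).** The C2–C3 bond is cut into aldehyde 2 and the (Z)-γ-(methoxymethoxy)allyl pinacol boronate 7. Compared with dihydroxylation of a cinnamyl precursor, this makes the carbon–carbon bond and both stereocentres at once and delivers the two oxygens already differentiated (free at C2, MOM at C3). Compared with an aldol approach, C3 is never alpha to a carbonyl while it is being set. The forward reaction must be syn-selective (from the Z geometry) and face-selective (from a chiral phosphoric acid).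

**7 ⇒ 4 ⇒ 3, and 2 ⇒ 1.** Boronate 7 comes from allyl ether 4 by lithiation and borylation (through 5 and 6), and 4 from allyl alcohol 3. Aldehyde 2 is the MOM ether of vanillin 1. All of ring B and the three carbons of ring C thus come from two commodity chemicals.

**20 ⇒ 19 ⇒ 15 ⇒ 14 ⇒ 13 + 16.** The THP acetal is cut from 20 to give phenol 19, then the C6–prenyl bond is cut (to prenyl bromide 16) and the silyl ether, MOM ethers and finally phloroglucinol 13 are reached. The prenyl group must enter between the two MOM ethers. A third acetal on the remaining oxygen would compete as a directing group, so that oxygen is first masked as a bulky, non-coordinating triisopropylsilyl ether (15). The silyl group is removed in the prenylation flask and replaced by THP for the second metalation. The only non-selective event is the statistical bis-protection of 13 to 14, which is accepted because it is the first step on the cheapest material.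

## Roads not taken

**Alternative 1:** Rings C and A are both unravelled by cutting O1–C8a and C4a–C5. The precursor is the open-chain triketo ester A2, which carries the anti diol unit at one end and the prenyl group on the carbon between the ester and the first ketone. In the forward key step the C2 hydroxyl would add to the C8a ketone and dehydrate to a dihydropyranone. C4a would then attack the ester, and aromatisation would give A1, the 3,4'-bis-MOM ether of 26.
- Merits: the 6- versus 8-prenyl question disappears because the prenyl position is written into the chain. Two rings form in one operation and only two acetals remain to be cleaved. On the regiochemistry of ring A this road is better than the chosen one.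
- Weak points: A2 is a poly-β-carbonyl chain ending in an α-alkoxy-β-hydroxy ketone. Retro-aldol cleavage, dehydration and epimerisation at C3 are all open, several aldol modes compete with the desired Claisen closure, and assembling A2 needs polyanion chemistry beside the sensitive diol. The anti diol with C2 already in the target configuration would also need its own asymmetric synthesis.
- Comparison: the chosen plan spends four steps on differentiating the ring A oxygens, but it never exposes C3 to enolising conditions before the ring is closed.

**Alternative 2:** The C2–aryl bond is cut, giving chromone A4 and arylboronic acid A5. The forward key step is an asymmetric conjugate arylation with Pd(OCOCF3)2 and a tert-butyl pyridine–oxazoline ligand, giving flavanone A3 with C2 set directly in the closed ring.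
- Merits: catalytic asymmetric induction, high convergence, late introduction of ring B and a very short sequence to the flavanone. In step count to that stage it beats the chosen plan.
- Weak points: A3 lacks the C3 oxygen. Introducing it by enolate oxidation is the hard part for this target: flavanone enolates open by β-elimination of the ring phenoxide, which racemises C2, and the peracid or dioxirane oxidants of silyl enol ether routes attack the prenyl alkene. The 5-alkoxy group peri to the carbonyl and the electron-rich ring make A4 a poor acceptor. Making A4 meets the same 6- versus 8-prenyl ambiguity at its own ring closure.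
- Comparison: the chosen plan sets C3 first and absolutely and lets C2 follow by a stereospecific closure, at the price of more steps.

**Alternative 3:** O1–C8a and C4–C4a are cut at once. Fluoride (CsF) would generate the 3,5-dioxygenated 4-prenylbenzyne from silyl triflate A7. The cesium alkoxide of hydroxy ester A8 would add at the aryne carbon remote from the flanking oxygen, and the aryl anion would close onto the ester, giving A6, which is identical with 25.
- Merits: this is the most convergent road. The known preference of 3-alkoxyarynes places the nucleophile where O1 belongs, so no differentiation of the ring A oxygens is needed, and 25 would be reached without the oxidation, unmasking and Mitsunobu steps. If it worked it would be clearly shorter.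
- Weak points: the alkoxide of a β-hydroxy ester is prone to retro-aldol cleavage and to epimerisation at the α-carbon. A secondary benzylic alkoxide is a poorer aryne partner than a phenoxide. The aryl anion must acylate faster than it is protonated. The prenyl alkene can intercept the aryne in an ene reaction. A7 needs a multistep synthesis, and A8 needs the anti diol from a separate asymmetric method.
- Comparison: the chosen plan forms the same two bonds in separate steps, each of a type with known tolerance for the groups present.

Key step: step 4

Assumption: the (R)-enantiomer of the phosphoric acid is taken to direct the γ-alkoxyallyl group to the Re face of 2, as it does for allyl and crotyl pinacol boronates with aryl aldehydes; should the alkoxy substituent reverse this sense, the (S)-enantiomer would be used with no other change.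

## Route

Step 1
Reactants: 1 vanillin
Product: 2 3-methoxy-4-(methoxymethoxy)benzaldehyde
Conditions: MOMCl, i-Pr2NEt, CH2Cl2, 0 °C → rt
Reagents that add atoms: chloromethyl methyl ether, COCCl
Why: O-alkylation of the phenol with the chloromethyl ether (acetal formation) under amine base; the aldehyde is untouched. The MOM group survives every later step and leaves in the last one.

Step 2
Reactants: 3 allyl alcohol
Product: 4 3-(methoxymethoxy)prop-1-ene
Conditions: MOMCl, i-Pr2NEt, CH2Cl2, 0 °C → rt; distillation
Reagents that add atoms: chloromethyl methyl ether, COCCl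
Why: The same O-alkylation on a primary alcohol; the volatile acetal is purified by distillation. Its oxygen becomes the C3 oxygen of the target, already protected.

Step 3
Reactants: 4 3-(methoxymethoxy)prop-1-ene
Product: 7 (Z)-2-[3-(methoxymethoxy)prop-2-en-1-yl]-4,4,5,5-tetramethyl-1,3,2-dioxaborolane, via (Z)-[3-(methoxymethoxy)allyl]lithium 5 (not isolated), via its lithium isopropoxy pinacol borate 6 (not isolated)
Conditions: s-BuLi, THF, −78 °C; i-PrOBpin, −78 °C; AcOH, −78 °C → rt
Reagents that add atoms: 2-isopropoxy-4,4,5,5-tetramethyl-1,3,2-dioxaborolane, CC(C)OB1OC(C)(C)C(C)(C)O1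
Why: α-Lithiation of the allyl ether should give the internally chelated (Z)-alkoxyallyllithium, which boron electrophiles capture at the unsubstituted γ-terminus (lithiation–borylation). Protonolysis of the borate releases isopropanol and the pinacol boronate with the Z geometry retained.

Step 4
Reactants: 2 3-methoxy-4-(methoxymethoxy)benzaldehyde, 7 (Z)-2-[3-(methoxymethoxy)prop-2-en-1-yl]-4,4,5,5-tetramethyl-1,3,2-dioxaborolane
Product: 9 (1S,2S)-1-[3-methoxy-4-(methoxymethoxy)phenyl]-2-(methoxymethoxy)but-3-en-1-ol, via the O-pinacolboryl ether 8 (not isolated)
Conditions: 7 (1.3 equiv), (R)-3,3'-bis(2,4,6-triisopropylphenyl)-1,1'-binaphthyl-2,2'-diyl hydrogen phosphate (5 mol%), 4 Å MS, toluene, −30 °C; then aq. NaHCO3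
Reagents that add atoms: none
Why: Boron binds the aldehyde oxygen and the alkoxy-bearing γ-carbon of 7 attacks the carbonyl carbon through a closed six-membered chair transition state with allylic transposition, forming the future C2–C3 bond. The phosphoric acid hydrogen-bonds through P–OH to a pinacol oxygen and through P=O to the formyl hydrogen, which raises the Lewis acidity of boron and fixes the aldehyde in the chiral pocket; the closest known reaction type is the chiral-phosphoric-acid-catalysed allyl-, crotyl- and γ-alkoxyallylboration of aromatic aldehydes with pinacol boronates. No ring closes. The carbinol centre (future C2) is set by the catalyst, which exposes the Re face of 2 and so gives the 1S configuration. The alkoxy-bearing centre (future C3) is set relative to it by the Z geometry of 7: the (Z)-alkoxy group is axial and the aryl group equatorial in the chair, which gives the syn (2S) product. The step needs face selectivity and syn selectivity; the aldehyde cannot enolise, its electron-rich ring slows the uncatalysed background reaction at −30 °C, and the Z-boronate is configurationally stable at that temperature. The aryl and enol MOM acetals should tolerate the weak acid in dry toluene, and the aqueous work-up hydrolyses 8 to 9.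

Step 5
Reactants: 9 (1S,2S)-1-[3-methoxy-4-(methoxymethoxy)phenyl]-2-(methoxymethoxy)but-3-en-1-ol
Product: 10 triethyl{(1S,2S)-1-[3-methoxy-4-(methoxymethoxy)phenyl]-2-(methoxymethoxy)but-3-enyloxy}silane
Conditions: TESCl, imidazole, DMF, 0 °C → rt
Reagents that add atoms: chlorotriethylsilane, CC[Si](Cl)(CC)CC
Why: Silylation of the secondary benzylic alcohol with the chlorosilane and imidazole; silyl triflates are avoided because they attack acetals. The TES ether is chosen because aqueous acetic acid later removes it together with the phenolic THP group.

Step 6
Reactants: 10 triethyl{(1S,2S)-1-[3-methoxy-4-(methoxymethoxy)phenyl]-2-(methoxymethoxy)but-3-enyloxy}silane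
Product: 12 (2R,3S)-3-[3-methoxy-4-(methoxymethoxy)phenyl]-2-(methoxymethoxy)-3-(triethylsilyloxy)propanal, via the 1,2,4-trioxolane ozonide 11 (not isolated)
Conditions: O3, CH2Cl2, −78 °C (Sudan Red 7B end point); PPh3, −78 °C → rt
Reagents that add atoms: ozone, [O-][O+]=O
Why: Ozonolysis of the only alkene (cycloaddition, Criegee rearrangement to the ozonide, phosphine reduction) unveils C4 as an aldehyde; the monosubstituted alkene reacts much faster than the dialkoxyarene and the dye marks the end point. No prenyl group is present yet. The α-alkoxy aldehyde is used at once to protect its α-stereocentre.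

Step 7
Reactants: 13 phloroglucinol
Product: 14 3,5-bis(methoxymethoxy)phenol
Conditions: MOMCl (2.0 equiv), i-Pr2NEt, CH2Cl2/DMF, 0 °C → rt
Reagents that add atoms: chloromethyl methyl ether, COCCl
Why: Statistical double O-alkylation of the symmetric triol; the mono- and tris-ethers are separated by chromatography and the mono-ether is resubmitted. The one oxygen left free is the future O1.

Step 8
Reactants: 14 3,5-bis(methoxymethoxy)phenol
Product: 15 [3,5-bis(methoxymethoxy)phenoxy]triisopropylsilane
Conditions: TIPSCl, imidazole, DMF, rt
Reagents that add atoms: chlorotriisopropylsilane, CC(C)[Si](Cl)(C(C)C)C(C)C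
Why: Silylation of the phenol. The bulky, non-coordinating silyl ether shields its two ortho positions and leaves the carbon between the two MOM ethers as the only site for the next metalation.

Step 9
Reactants: 15 [3,5-bis(methoxymethoxy)phenoxy]triisopropylsilane, 16 prenyl bromide
Product: 19 3,5-bis(methoxymethoxy)-4-(3-methylbut-2-en-1-yl)phenol, via the C4-lithiated silyl ether 17 (not isolated), via the prenylated silyl ether 18 (not isolated)
Conditions: n-BuLi, THF, 0 °C; CuI (10 mol%), 16 (0.95 equiv), −78 → 0 °C; then Bu4NF, rt; AcOH
Reagents that add atoms: none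
Why: Directed ortho-metalation between the two MOM ethers, then copper-catalysed SN2 alkylation with the allylic bromide (copper suppresses attack at the tertiary terminus), then fluoride desilylation in the same flask. The bromide is the limiting reagent so that no alkylating agent remains when the phenoxide is set free.

Step 10
Reactants: 19 3,5-bis(methoxymethoxy)-4-(3-methylbut-2-en-1-yl)phenol
Product: 20 2-[3,5-bis(methoxymethoxy)-4-(3-methylbut-2-en-1-yl)phenoxy]tetrahydro-2H-pyran
Conditions: 3,4-dihydro-2H-pyran, pyridinium p-toluenesulfonate (5 mol%), CH2Cl2, rt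
Reagents that add atoms: 3,4-dihydro-2H-pyran, C1=COCCC1
Why: Acid-catalysed addition of the phenol to the enol ether (tetrahydropyranylation). The THP acetal directs lithiation as MOM does but is far more acid-labile, which marks the future O1 for selective release.

Step 11
Reactants: 20 2-[3,5-bis(methoxymethoxy)-4-(3-methylbut-2-en-1-yl)phenoxy]tetrahydro-2H-pyran, 12 (2R,3S)-3-[3-methoxy-4-(methoxymethoxy)phenyl]-2-(methoxymethoxy)-3-(triethylsilyloxy)propanal
Product: 22 (1RS,2S,3S)-1-[2,4-bis(methoxymethoxy)-3-(3-methylbut-2-en-1-yl)-6-(tetrahydro-2H-pyran-2-yloxy)phenyl]-3-[3-methoxy-4-(methoxymethoxy)phenyl]-2-(methoxymethoxy)-3-(triethylsilyloxy)propan-1-ol, via the ring-lithiated arene 21 (not isolated)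
Conditions: 20 (1.3 equiv), n-BuLi, THF, 0 °C; 12, −78 °C; AcOH, −78 °C
Reagents that add atoms: none
Why: Directed ortho-metalation at one of the two equivalent ring positions flanked by the THP and MOM acetals, then 1,2-addition of the aryllithium to the aldehyde, forming C4–C4a. The configuration of the new carbinol is irrelevant because it is oxidised next; the low temperature and acidic quench guard against silyl migration and α-epimerisation.

Step 12
Reactants: 22 (1RS,2S,3S)-1-[2,4-bis(methoxymethoxy)-3-(3-methylbut-2-en-1-yl)-6-(tetrahydro-2H-pyran-2-yloxy)phenyl]-3-[3-methoxy-4-(methoxymethoxy)phenyl]-2-(methoxymethoxy)-3-(triethylsilyloxy)propan-1-ol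
Product: 23 (2R,3S)-1-[2,4-bis(methoxymethoxy)-3-(3-methylbut-2-en-1-yl)-6-(tetrahydro-2H-pyran-2-yloxy)phenyl]-3-[3-methoxy-4-(methoxymethoxy)phenyl]-2-(methoxymethoxy)-3-(triethylsilyloxy)propan-1-one
Conditions: Dess–Martin periodinane, NaHCO3, CH2Cl2, 0 °C → rt
Reagents that add atoms: none
Why: Dess–Martin oxidation of the hindered secondary carbinol under buffered, non-basic conditions; both carbinol epimers converge on one ketone. The prenyl alkene, the acetals and the silyl ether are inert, and the new α-centre (C3) is not enolised.

Step 13
Reactants: 23 (2R,3S)-1-[2,4-bis(methoxymethoxy)-3-(3-methylbut-2-en-1-yl)-6-(tetrahydro-2H-pyran-2-yloxy)phenyl]-3-[3-methoxy-4-(methoxymethoxy)phenyl]-2-(methoxymethoxy)-3-(triethylsilyloxy)propan-1-one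
Product: 24 (2R,3S)-3-hydroxy-1-[6-hydroxy-2,4-bis(methoxymethoxy)-3-(3-methylbut-2-en-1-yl)phenyl]-3-[3-methoxy-4-(methoxymethoxy)phenyl]-2-(methoxymethoxy)propan-1-one
Conditions: AcOH/THF/H2O (3:1:1), 40 °C
Reagents that add atoms: none
Why: Mild acid hydrolysis should cleave the triethylsilyl ether and the aryl THP acetal while the much less labile formaldehyde-derived MOM acetals stay. Water is the only nucleophile present, so the benzylic position cannot be etherified.

Step 14
Reactants: 24 (2R,3S)-3-hydroxy-1-[6-hydroxy-2,4-bis(methoxymethoxy)-3-(3-methylbut-2-en-1-yl)phenyl]-3-[3-methoxy-4-(methoxymethoxy)phenyl]-2-(methoxymethoxy)propan-1-one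
Product: 25 (2R,3R)-2-[3-methoxy-4-(methoxymethoxy)phenyl]-3,5,7-tris(methoxymethoxy)-6-(3-methylbut-2-en-1-yl)chroman-4-one
Conditions: PPh3, DIAD, THF (0.02 M), 0 °C → rt
Reagents that add atoms: none
Why: Intramolecular Mitsunobu etherification: the benzylic C2 hydroxyl is activated as its oxyphosphonium ion and displaced by the only free phenol (6-exo-tet) with inversion, turning the syn open chain into the trans (2R,3R) ring. This closure of 2'-hydroxy-β-hydroxy ketones to flavanones and dihydroflavonols is an established reaction type. C3 is not touched, and the phenol para to the prenyl group is the only one available, which fixes the 6-prenyl regiochemistry.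

Step 15
Reactants: 25 (2R,3R)-2-[3-methoxy-4-(methoxymethoxy)phenyl]-3,5,7-tris(methoxymethoxy)-6-(3-methylbut-2-en-1-yl)chroman-4-one
Product: 26 (2R,3R)-3,5,7-trihydroxy-2-(4-hydroxy-3-methoxyphenyl)-6-(3-methylbut-2-en-1-yl)chroman-4-one
Conditions: HCl (3 M aq.), MeOH, 45 °C
Reagents that add atoms: none
Why: Acid-catalysed acetal methanolysis removes all four MOM groups as dimethoxymethane; the trans ring is the stable diastereomer under these conditions. Moderate temperature and short exposure are chosen so that the prenyl alkene does not add the neighbouring phenols.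

## Compound list

1 | vanillin (4-hydroxy-3-methoxybenzaldehyde) | COc1cc(C=O)ccc1O | starting material
2 | 3-methoxy-4-(methoxymethoxy)benzaldehyde | COCOc1ccc(C=O)cc1OC | intermediate
3 | allyl alcohol (prop-2-en-1-ol) | C=CCO | starting material
4 | 3-(methoxymethoxy)prop-1-ene (allyl methoxymethyl ether) | C=CCOCOC | intermediate
5 | (Z)-[3-(methoxymethoxy)allyl]lithium | [Li]C/C=C\OCOC | intermediate
6 | lithium isopropoxy[(Z)-3-(methoxymethoxy)allyl](pinacolato)borate | [Li+].COCO/C=C\C[B-]1(OC(C)C)OC(C)(C)C(C)(C)O1 | intermediate
7 | (Z)-2-[3-(methoxymethoxy)prop-2-en-1-yl]-4,4,5,5-tetramethyl-1,3,2-dioxaborolane | COCO/C=C\CB1OC(C)(C)C(C)(C)O1 | intermediate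
8 | 2-{(1S,2S)-1-[3-methoxy-4-(methoxymethoxy)phenyl]-2-(methoxymethoxy)but-3-enyloxy}-4,4,5,5-tetramethyl-1,3,2-dioxaborolane (O-pinacolboryl ether of 9) | C=C[C@H](OCOC)[C@@H](OB1OC(C)(C)C(C)(C)O1)c1ccc(OCOC)c(OC)c1 | intermediate
9 | (1S,2S)-1-[3-methoxy-4-(methoxymethoxy)phenyl]-2-(methoxymethoxy)but-3-en-1-ol (syn) | C=C[C@H](OCOC)[C@@H](O)c1ccc(OCOC)c(OC)c1 | intermediate
10 | triethyl{(1S,2S)-1-[3-methoxy-4-(methoxymethoxy)phenyl]-2-(methoxymethoxy)but-3-enyloxy}silane | C=C[C@H](OCOC)[C@@H](O[Si](CC)(CC)CC)c1ccc(OCOC)c(OC)c1 | intermediate
11 | 1,2,4-trioxolane (secondary ozonide) of 10, both epimers at the ring carbon, side-chain configuration as in 10 | C1OOC(O1)[C@H](OCOC)[C@@H](O[Si](CC)(CC)CC)c1ccc(OCOC)c(OC)c1 | intermediate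
12 | (2R,3S)-3-[3-methoxy-4-(methoxymethoxy)phenyl]-2-(methoxymethoxy)-3-(triethylsilyloxy)propanal | O=C[C@H](OCOC)[C@@H](O[Si](CC)(CC)CC)c1ccc(OCOC)c(OC)c1 | intermediate
13 | phloroglucinol (benzene-1,3,5-triol) | Oc1cc(O)cc(O)c1 | starting material
14 | 3,5-bis(methoxymethoxy)phenol | COCOc1cc(O)cc(OCOC)c1 | intermediate
15 | [3,5-bis(methoxymethoxy)phenoxy]triisopropylsilane | COCOc1cc(OCOC)cc(O[Si](C(C)C)(C(C)C)C(C)C)c1 | intermediate
16 | prenyl bromide (1-bromo-3-methylbut-2-ene) | CC(C)=CCBr | starting material
17 | [2,6-bis(methoxymethoxy)-4-(triisopropylsilyloxy)phenyl]lithium | [Li]c1c(OCOC)cc(O[Si](C(C)C)(C(C)C)C(C)C)cc1OCOC | intermediate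
18 | [3,5-bis(methoxymethoxy)-4-(3-methylbut-2-en-1-yl)phenoxy]triisopropylsilane | CC(C)=CCc1c(OCOC)cc(O[Si](C(C)C)(C(C)C)C(C)C)cc1OCOC | intermediate
19 | 3,5-bis(methoxymethoxy)-4-(3-methylbut-2-en-1-yl)phenol | CC(C)=CCc1c(OCOC)cc(O)cc1OCOC | intermediate
20 | 2-[3,5-bis(methoxymethoxy)-4-(3-methylbut-2-en-1-yl)phenoxy]tetrahydro-2H-pyran (racemic at the acetal carbon) | CC(C)=CCc1c(OCOC)cc(OC2CCCCO2)cc1OCOC | intermediate
21 | [2,4-bis(methoxymethoxy)-3-(3-methylbut-2-en-1-yl)-6-(tetrahydro-2H-pyran-2-yloxy)phenyl]lithium | CC(C)=CCc1c(OCOC)cc(OC2CCCCO2)c([Li])c1OCOC | intermediate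
22 | (1RS,2S,3S)-1-[2,4-bis(methoxymethoxy)-3-(3-methylbut-2-en-1-yl)-6-(tetrahydro-2H-pyran-2-yloxy)phenyl]-3-[3-methoxy-4-(methoxymethoxy)phenyl]-2-(methoxymethoxy)-3-(triethylsilyloxy)propan-1-ol (both carbinol epimers; acetal carbon unassigned) | CC(C)=CCc1c(OCOC)cc(OC2CCCCO2)c(C(O)[C@H](OCOC)[C@@H](O[Si](CC)(CC)CC)c2ccc(OCOC)c(OC)c2)c1OCOC | intermediate
23 | (2R,3S)-1-[2,4-bis(methoxymethoxy)-3-(3-methylbut-2-en-1-yl)-6-(tetrahydro-2H-pyran-2-yloxy)phenyl]-3-[3-methoxy-4-(methoxymethoxy)phenyl]-2-(methoxymethoxy)-3-(triethylsilyloxy)propan-1-one (acetal carbon unassigned) | CC(C)=CCc1c(OCOC)cc(OC2CCCCO2)c(C(=O)[C@H](OCOC)[C@@H](O[Si](CC)(CC)CC)c2ccc(OCOC)c(OC)c2)c1OCOC | intermediate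
24 | (2R,3S)-3-hydroxy-1-[6-hydroxy-2,4-bis(methoxymethoxy)-3-(3-methylbut-2-en-1-yl)phenyl]-3-[3-methoxy-4-(methoxymethoxy)phenyl]-2-(methoxymethoxy)propan-1-one | CC(C)=CCc1c(OCOC)cc(O)c(C(=O)[C@H](OCOC)[C@@H](O)c2ccc(OCOC)c(OC)c2)c1OCOC | intermediate
25 | (2R,3R)-2-[3-methoxy-4-(methoxymethoxy)phenyl]-3,5,7-tris(methoxymethoxy)-6-(3-methylbut-2-en-1-yl)chroman-4-one | COCOc1ccc([C@H]2Oc3cc(OCOC)c(CC=C(C)C)c(OCOC)c3C(=O)[C@@H]2OCOC)cc1OC | intermediate
26 | (2R,3R)-3,5,7-trihydroxy-2-(4-hydroxy-3-methoxyphenyl)-6-(3-methylbut-2-en-1-yl)chroman-4-one (CNP0371910.1) | COc1cc([C@H]2Oc3cc(O)c(CC=C(C)C)c(O)c3C(=O)[C@@H]2O)ccc1O | target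

## Step count and risks

Total step count: 15. Longest linear sequence: 10 steps (steps 2, 3, 4, 5, 6, 11, 12, 13, 14, 15, from allyl alcohol 3 to 26).

Least certain steps:

**Step 4 (key step).** The γ-alkoxy substituent may weaken the face discrimination by the phosphoric acid. Z-to-E isomerisation or a boratropic shift of 7 would erode the syn preference, and the acid may slowly decompose the enol acetal of 7 before the slow, electron-rich aldehyde is consumed. The fallback moves stereocontrol from the catalyst to a stoichiometric chiral borane and sets out from 4 and 2. Ether 4 is lithiated to 5 as in step 3 and transferred to (+)-B-methoxydiisopinocampheylborane (from (−)-α-pinene). BF3·OEt2 then releases [(Z)-3-(methoxymethoxy)prop-2-en-1-yl]bis[(1S,2R,3S,5S)-2,6,6-trimethylbicyclo[3.1.1]heptan-3-yl]borane F1, which should add to 2 at −78 °C through the same chair transition state on the Re face. Oxidative work-up with NaOH and H2O2 returns to the route at 9.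

**Step 14.** The activated β-hydroxy ketone may eliminate towards the α-alkoxy chalcone (which would erase C3) faster than the phenol displaces, and partial ionisation at the para-oxygenated benzylic carbon may loosen the inversion. The fallback sets out from 24 and returns at 25 and makes no new compound (F0). It replaces the stereospecific displacement by a stereoconvergent ionisation. In 1,1,1,3,3,3-hexafluoropropan-2-ol at 40 °C, if necessary with a trace of pyridinium p-toluenesulfonate, the benzylic alcohol should ionise without base, and the neighbouring phenol should trap the cation through a chair in which the aryl group and the C3 substituent are both equatorial. The trans configuration at C2 would then be dictated by C3 rather than by inversion.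

**Step 11.** Lateral metalation at the benzylic and allylic CH2 of the prenyl group may compete with ring metalation, and the hindered aryllithium may enolise the α-alkoxy aldehyde instead of adding. The fallback fixes the metalation site with a halogen and sets out from 19. Ortho-bromination of the free phenol (NBS, CH2Cl2, −78 °C) should give 2-bromo-3,5-bis(methoxymethoxy)-4-(3-methylbut-2-en-1-yl)phenol F2, and tetrahydropyranylation as in step 10 gives 2-[2-bromo-3,5-bis(methoxymethoxy)-4-(3-methylbut-2-en-1-yl)phenoxy]tetrahydro-2H-pyran F3. Bromine–lithium exchange with n-BuLi at −78 °C then returns to the route at 21, which is formed cold and free of any lateral anion before 12 is added.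

**Step 6.** The dialkoxyarene may be over-oxidised by ozone, and the α-alkoxy aldehyde may epimerise during reduction of the ozonide. The fallback sets out from 10. Dihydroxylation with OsO4 (catalytic) and N-methylmorpholine N-oxide in acetone/water should give (2RS,3S,4S)-4-[3-methoxy-4-(methoxymethoxy)phenyl]-3-(methoxymethoxy)-4-(triethylsilyloxy)butane-1,2-diol F4. Glycol cleavage with NaIO4 in buffered THF/water returns to the route at 12.

**Step 15.** Under acid the prenyl alkene may add the C5 or C7 hydroxyl (chroman formation), while the aliphatic acetal at O3 cleaves more slowly than the three aryl acetals and so prolongs the exposure. The fallback sets out from 25, returns at 26 and makes no new compound (F0). It replaces protic solvolysis by Lewis-acid-assisted transfer of the methoxymethyl groups to a soft thiol (ZnBr2, propane-1-thiol, CH2Cl2, 0 °C → rt). No strong protic acid is present to protonate the alkene.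

## Further compounds

F1 | step 4 | [(Z)-3-(methoxymethoxy)prop-2-en-1-yl]bis[(1S,2R,3S,5S)-2,6,6-trimethylbicyclo[3.1.1]heptan-3-yl]borane | COCO/C=C\CB([C@H]1C[C@H]2C[C@@H]([C@@H]1C)C2(C)C)[C@H]1C[C@H]2C[C@@H]([C@@H]1C)C2(C)C
F0 | step 14 | none | none
F2 | step 11 | 2-bromo-3,5-bis(methoxymethoxy)-4-(3-methylbut-2-en-1-yl)phenol | CC(C)=CCc1c(OCOC)cc(O)c(Br)c1OCOC
F3 | step 11 | 2-[2-bromo-3,5-bis(methoxymethoxy)-4-(3-methylbut-2-en-1-yl)phenoxy]tetrahydro-2H-pyran | CC(C)=CCc1c(OCOC)cc(OC2CCCCO2)c(Br)c1OCOC
F4 | step 6 | (2RS,3S,4S)-4-[3-methoxy-4-(methoxymethoxy)phenyl]-3-(methoxymethoxy)-4-(triethylsilyloxy)butane-1,2-diol | OCC(O)[C@H](OCOC)[C@@H](O[Si](CC)(CC)CC)c1ccc(OCOC)c(OC)c1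
F0 | step 15 | none | none
A1 | alternative 1 | (2R,3R)-5,7-dihydroxy-2-[3-methoxy-4-(methoxymethoxy)phenyl]-3-(methoxymethoxy)-6-(3-methylbut-2-en-1-yl)chroman-4-one | COCOc1ccc([C@H]2Oc3cc(O)c(CC=C(C)C)c(O)c3C(=O)[C@@H]2OCOC)cc1OC
A2 | alternative 1 | methyl (8R,9R)-9-hydroxy-9-[3-methoxy-4-(methoxymethoxy)phenyl]-8-(methoxymethoxy)-2-(3-methylbut-2-en-1-yl)-3,5,7-trioxononanoate (epimers at C2) | COC(=O)C(CC=C(C)C)C(=O)CC(=O)CC(=O)[C@H](OCOC)[C@H](O)c1ccc(OCOC)c(OC)c1
A3 | alternative 2 | (2S)-2-[3-methoxy-4-(methoxymethoxy)phenyl]-5,7-bis(methoxymethoxy)-6-(3-methylbut-2-en-1-yl)chroman-4-one | COCOc1ccc([C@H]2Oc3cc(OCOC)c(CC=C(C)C)c(OCOC)c3C(=O)C2)cc1OC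
A4 | alternative 2 | 5,7-bis(methoxymethoxy)-6-(3-methylbut-2-en-1-yl)-4H-chromen-4-one | CC(C)=CCc1c(OCOC)cc2occc(=O)c2c1OCOC
A5 | alternative 2 | [3-methoxy-4-(methoxymethoxy)phenyl]boronic acid | COCOc1ccc(B(O)O)cc1OC
A6 | alternative 3 | (2R,3R)-2-[3-methoxy-4-(methoxymethoxy)phenyl]-3,5,7-tris(methoxymethoxy)-6-(3-methylbut-2-en-1-yl)chroman-4-one | COCOc1ccc([C@H]2Oc3cc(OCOC)c(CC=C(C)C)c(OCOC)c3C(=O)[C@@H]2OCOC)cc1OC
A7 | alternative 3 | 3,5-bis(methoxymethoxy)-4-(3-methylbut-2-en-1-yl)-2-(trimethylsilyl)phenyl trifluoromethanesulfonate | CC(C)=CCc1c(OCOC)cc(OS(=O)(=O)C(F)(F)F)c([Si](C)(C)C)c1OCOC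
A8 | alternative 3 | methyl (2R,3R)-3-hydroxy-3-[3-methoxy-4-(methoxymethoxy)phenyl]-2-(methoxymethoxy)propanoate | COC(=O)[C@H](OCOC)[C@H](O)c1ccc(OCOC)c(OC)c1
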